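**Strategy.** Torilin (guaiane numbering) is disconnected at the C3–C4 bond of its cyclopentenone (ring A, C1–C5), the bond between the ketone carbon and the methyl-bearing enone carbon. Because C4 carries C15 and sits on the ring-fusion carbon C5, it is a latent acetyl group, and C3 is a latent aldehyde two carbons from C1. The key step, a carbene-catalysed crossed benzoin cyclisation, inverts the polarity of C3, closes ring A and leaves at C4 the hydroxyl whose loss gives the C4=C5 enone. The precursor is a keto aldehyde on a fully substituted cycloheptane (ring B), itself made by an enantioselective formal [4+3] cycloaddition that sets C10 and marks C5/C1 with an enol ether.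

Key step: step 11

Remark on numbering: guaiane numbers are used throughout. Ring A is C1–C2–C3(=O)–C4(C15)=C5; ring B is C1, C5, C6, C7, C8, C9, C10; C11 (with C12 and C13) is on C7; C14 is on C10.
Remark on assumptions: ethyl 2-diazo-3-oxobutanoate (1) is taken as a purchasable material, and the R-configured dirhodium catalyst is assumed to deliver (10S); if the opposite sense were found, its enantiomer would be used.

**Step 1**
Reactants: 1 ethyl 2-diazo-3-oxobutanoate
Product: 2 ethyl 3-[(tert-butyldimethylsilyl)oxy]-2-diazobut-3-enoate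
Conditions: TBSOTf, Et3N, CH2Cl2, 0 °C
Reagents that add atoms: tert-butyldimethylsilyl trifluoromethanesulfonate CC(C)(C)[Si](C)(C)OS(=O)(=O)C(F)(F)F
Why: Soft enolisation of the acetyl group and O-silylation (silyl enol ether formation) should give the siloxy-substituted vinyldiazoacetate without touching the diazo group; no stereocentre is formed.

**Step 2**
Reactants: 3 (E)-pent-3-en-2-one
Product: 4 (E)-triisopropyl(penta-1,3-dien-2-yloxy)silane
Conditions: TIPSOTf, Et3N, CH2Cl2, 0 °C
Reagents that add atoms: triisopropylsilyl trifluoromethanesulfonate CC(C)[Si](OS(=O)(=O)C(F)(F)F)(C(C)C)C(C)C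
Why: Soft enolisation at the α′-methyl group (silyl enol ether formation) should give the cross-conjugated 2-siloxydiene with the E-propenyl geometry retained.

**Step 3**
Reactants: 2 ethyl 3-[(tert-butyldimethylsilyl)oxy]-2-diazobut-3-enoate; 4 (E)-triisopropyl(penta-1,3-dien-2-yloxy)silane
Product: 6 ethyl (4S)-2-[(tert-butyldimethylsilyl)oxy]-4-methyl-6-[(triisopropylsilyl)oxy]cyclohepta-1,5-diene-1-carboxylate, via cis-divinylcyclopropane 5 (not isolated)
Conditions: Rh2(R-PTAD)4 [dirhodium tetrakis((R)-(1-adamantyl)phthalimidoacetate)] (1 mol %), hexane, slow addition of 2, −20 °C → 40 °C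
Reagents that add atoms: none
Why: Rhodium-carbenoid cyclopropanation should take place at the electron-rich 1,1-disubstituted enol ether double bond (the E-disubstituted one is inert to donor/acceptor carbenoids) and the cis-divinylcyclopropane should undergo boat-type Cope rearrangement (tandem cyclopropanation/Cope rearrangement, a formal [4+3] cycloaddition), so that C10 is set by the chiral dirhodium carboxylate and relayed stereospecifically through the E-propenyl terminus.

**Step 4**
Reactants: 6 ethyl (4S)-2-[(tert-butyldimethylsilyl)oxy]-4-methyl-6-[(triisopropylsilyl)oxy]cyclohepta-1,5-diene-1-carboxylate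
Product: 8 ethyl (1S,2R,4S)-2-hydroxy-4-methyl-6-[(triisopropylsilyl)oxy]cyclohept-5-ene-1-carboxylate, via β-keto ester 7 (not isolated)
Conditions: K2CO3 (0.3 equiv), EtOH, 0 °C; then NaBH4, −40 → −20 °C
Reagents that add atoms: none
Why: Carbonate-catalysed ethanolysis should cleave only the vinylogous silyl ester (the simple TIPS enol ether is inert), and borohydride reduction of the rapidly C7-epimerising β-keto ester is expected to go through the epimer with the ester and the C10 methyl group cis, hydride adding to the free opposite face, which sets C7 and C8 all-cis to C14 (diastereoselective ketone reduction with dynamic epimerisation at C7).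

**Step 5**
Reactants: 8 ethyl (1S,2R,4S)-2-hydroxy-4-methyl-6-[(triisopropylsilyl)oxy]cyclohept-5-ene-1-carboxylate
Product: 9 (1R,2S,6S)-2-(2-hydroxypropan-2-yl)-6-methyl-4-[(triisopropylsilyl)oxy]cyclohept-4-en-1-ol
Conditions: MeMgBr (5 equiv), THF, 0 °C → rt
Reagents that add atoms: methylmagnesium bromide C[Mg]Br
Why: Double Grignard addition to the ester (after deprotonation of the hydroxyl) should give the tertiary carbinol C11 with C12 and C13; no stereocentre is changed.

**Step 6**
Reactants: 9 (1R,2S,6S)-2-(2-hydroxypropan-2-yl)-6-methyl-4-[(triisopropylsilyl)oxy]cyclohept-4-en-1-ol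
Product: 10 acetonide of diol 9 (8-O/11-O-isopropylidene acetal; cis-fused 1,3-dioxane; C5 TIPS enol ether retained; 7S,8R,10S)
Conditions: 2-methoxypropene, PPTS (5 mol %), CH2Cl2, 0 °C
Reagents that add atoms: 2-methoxypropene COC(C)=C
Why: Acid-catalysed acetal exchange with the far more easily protonated 2-methoxypropene (acetonide protection of the 1,3-diol) should close the cis-fused dioxane while sparing the TIPS enol ether.

**Step 7**
Reactants: 10 acetonide of diol 9
Product: 11 C5 enol triflate (C5=C1 double bond; OSO2CF3 on C5; 8,11-acetonide; 7S,8R,10S)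
Conditions: CsF, PhNTf2, DME, rt
Reagents that add atoms: N-phenylbis(trifluoromethanesulfonimide) O=S(=O)(N(c1ccccc1)S(=O)(=O)C(F)(F)F)C(F)(F)F
Why: Fluoride should cleave the Si–O bond to the regiodefined C5(O)=C1 enolate, which is O-triflated in situ (enol triflate formation from a silyl enol ether), so the double-bond position fixed in step 3 is kept.

**Step 8**
Reactants: 11 C5 enol triflate
Product: 13 methyl ketone (acetyl group on C5 of the C1=C5 cycloheptene; 8,11-acetonide; 7S,8R,10S), via 2-butoxydiene 12 (not isolated)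
Conditions: butyl vinyl ether, Pd(OAc)2 (5 mol %), dppp (10 mol %), Et3N, DMF, 70 °C; then 0.5 M HCl, THF, 0 °C
Reagents that add atoms: butyl vinyl ether C=COCCCC; water O
Why: Heck coupling of the vinyl triflate at the α-carbon of the electron-rich vinyl ether (cationic pathway with the bidentate phosphine) should give a 2-butoxydiene whose mild hydrolysis unveils the methyl ketone, placing C4 and C15 on C5.

**Step 9**
Reactants: 13 methyl ketone
Product: 15 keto alkene (1R,5R,7S,8R,10S; allyl on C1 trans to C14; acetyl on C5 trans to allyl; 8,11-acetonide), via silyl enol ether 14 (not isolated)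
Conditions: allylMgBr, CuI, LiCl, TMSCl, THF, −78 °C; then aqueous citric acid, rt
Reagents that add atoms: allylmagnesium bromide C=CC[Mg]Br
Why: TMSCl-accelerated conjugate addition of allylcopper to the β-carbon C1 should occur anti to the adjacent C10 methyl group, setting C1 with C2 trans to C14, and C5 is protonated on hydrolysis to the more stable trans ketone (C5 stays epimerisable and is removed later).

**Step 10**
Reactants: 15 keto alkene
Product: 17 keto aldehyde (1R,5R,7S,8R,10S)-8,11-(isopropylidenedioxy)-4-oxo-3,4-secoguaian-3-al, via ozonide 16 (not isolated)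
Conditions: O3, CH2Cl2, −78 °C; then PPh3, −78 °C → rt
Reagents that add atoms: ozone [O-][O+]=O
Why: Ozonolysis of the terminal alkene with reductive work-up should give the C3 aldehyde, the ketone, the acetonide and all stereocentres being inert.

**Step 11**
Reactants: 17 keto aldehyde
Product: 18 α-ketol 4-hydroxy-8,11-(isopropylidenedioxy)guaian-3-one (1R,7S,8R,10S; mixture at C4 and C5)
Conditions: 3-benzyl-5-(2-hydroxyethyl)-4-methylthiazolium chloride (20 mol %), DBU (15 mol %), t-BuOH, 40 °C, 0.02 M
Reagents that add atoms: none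
Why: The thiazol-2-ylidene formed by deprotonation of the salt adds to the C3 aldehyde and proton transfer gives the enaminol (acyl-anion equivalent), whose nucleophilic C3 attacks the C4 carbonyl of the acetyl group; collapse of the adduct releases the carbene and the tertiary α-ketol. The closest known reaction type is the intramolecular crossed aldehyde–ketone benzoin (acyloin) cyclisation of 1,5-keto aldehydes to 2-hydroxy-2-methylcyclopentanones. Ring A (C1–C2–C3–C4–C5) closes in the 5-exo-trig mode, the attacked C4=O bond lying outside the new ring. The new stereocentre C4 and the epimerisable C5 need no control because both become sp2 in step 12, while C1, C7, C8 and C10 are not touched. The step needs chemoselectivity for acyl-anion addition to the ketone over intermolecular aldehyde dimerisation and over base-mediated aldol condensation of the C15 methyl ketone enolate onto C3 (six-membered ring); the 1,5-disposition of C3 and C4 on adjacent ring carbons, high dilution and only catalytic base in a protic medium should secure this.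

**Step 12**
Reactants: 18 α-ketol
Product: 21 (1R,7S,8R,10S)-8,11-(isopropylidenedioxy)guai-4-en-3-one, via chlorosulfite 19 (not isolated), via exo-methylene ketone 20 (not isolated)
Conditions: SOCl2, pyridine, CH2Cl2, −20 → 0 °C; solvent exchange; then RuHCl(CO)(PPh3)3 (3 mol %), toluene, 80 °C
Reagents that add atoms: none
Why: Pyridine-induced elimination of the tertiary chlorosulfite (dehydration) should give the conjugated endo- and exo-alkenes, and ruthenium hydride-mediated double-bond migration (alkene isomerisation) should converge them on the tetrasubstituted C4=C5 enone under neutral conditions that leave C1 untouched.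

**Step 13**
Reactants: 21 (1R,7S,8R,10S)-8,11-(isopropylidenedioxy)guai-4-en-3-one
Product: 22 (1R,7S,8R,10S)-8,11-dihydroxyguai-4-en-3-one
Conditions: AcOH–H2O–THF (3:1:1), 40 °C
Reagents that add atoms: none
Why: Mild aqueous acid should hydrolyse the 1,3-dioxane acetal (acetonide cleavage) without affecting the enone or the tertiary alcohol.

**Step 14**
Reactants: 22 (1R,7S,8R,10S)-8,11-dihydroxyguai-4-en-3-one; 23 angelic acid
Product: 25 (1R,7S,8R,10S)-8-angeloyloxy-11-hydroxyguai-4-en-3-one, via mixed anhydride 24 (not isolated)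
Conditions: 23, 2,4,6-trichlorobenzoyl chloride, Et3N, toluene, rt; then 22, toluene, 75 °C
Reagents that add atoms: none
Why: The mixed 2,4,6-trichlorobenzoic anhydride (Yamaguchi esterification) should acylate the secondary C8 hydroxyl in preference to the tertiary C11 hydroxyl and, without a nucleophilic catalyst, keep the Z geometry of the angelate.

**Step 15**
Reactants: 25 (1R,7S,8R,10S)-8-angeloyloxy-11-hydroxyguai-4-en-3-one
Product: 26 torilin
Conditions: Ac2O, DMAP, Et3N, CH2Cl2, rt → 35 °C
Reagents that add atoms: acetic anhydride CC(=O)OC(C)=O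
Why: DMAP-catalysed acetylation of the remaining tertiary alcohol should complete the target, the angelate and the enone being inert to these conditions.

**Compound list**
1 | ethyl 2-diazo-3-oxobutanoate | CCOC(=O)C(=[N+]=[N-])C(C)=O | starting material
2 | ethyl 3-[(tert-butyldimethylsilyl)oxy]-2-diazobut-3-enoate | CCOC(=O)C(=[N+]=[N-])C(=C)O[Si](C)(C)C(C)(C)C | intermediate
3 | (E)-pent-3-en-2-one | C/C=C/C(C)=O | starting material
4 | (E)-triisopropyl(penta-1,3-dien-2-yloxy)silane | C=C(O[Si](C(C)C)(C(C)C)C(C)C)/C=C/C | intermediate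
5 | ethyl 1-[1-(tert-butyldimethylsilyloxy)ethenyl]-2-[(E)-prop-1-enyl]-2-(triisopropylsilyloxy)cyclopropane-1-carboxylate, the two alkenyl groups cis | CCOC(=O)[C@@]1(C(=C)O[Si](C)(C)C(C)(C)C)C[C@@]1(/C=C/C)O[Si](C(C)C)(C(C)C)C(C)C | intermediate (not isolated)
6 | ethyl (4S)-2-[(tert-butyldimethylsilyl)oxy]-4-methyl-6-[(triisopropylsilyl)oxy]cyclohepta-1,5-diene-1-carboxylate | CCOC(=O)C1=C(O[Si](C)(C)C(C)(C)C)C[C@H](C)C=C(O[Si](C(C)C)(C(C)C)C(C)C)C1 | intermediate
7 | ethyl (4S)-4-methyl-2-oxo-6-[(triisopropylsilyl)oxy]cyclohept-5-ene-1-carboxylate (C1 epimers, partly enolised) | O=C1C[C@H](C)C=C(O[Si](C(C)C)(C(C)C)C(C)C)CC1C(=O)OCC | intermediate (not isolated)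
8 | ethyl (1S,2R,4S)-2-hydroxy-4-methyl-6-[(triisopropylsilyl)oxy]cyclohept-5-ene-1-carboxylate | O[C@@H]1C[C@H](C)C=C(O[Si](C(C)C)(C(C)C)C(C)C)C[C@@H]1C(=O)OCC | intermediate
9 | (1R,2S,6S)-2-(2-hydroxypropan-2-yl)-6-methyl-4-[(triisopropylsilyl)oxy]cyclohept-4-en-1-ol | O[C@@H]1C[C@H](C)C=C(O[Si](C(C)C)(C(C)C)C(C)C)C[C@@H]1C(C)(C)O | intermediate
10 | acetonide of 9 (8-O/11-O-isopropylidene acetal, cis-fused 1,3-dioxane; 7S,8R,10S) | CC1(C)O[C@@H]2C[C@H](C)C=C(O[Si](C(C)C)(C(C)C)C(C)C)C[C@@H]2C(C)(C)O1 | intermediate
11 | C5 enol triflate of the C5=C1 cycloheptene, 8,11-acetonide (7S,8R,10S) | CC1(C)O[C@@H]2C[C@H](C)C=C(OS(=O)(=O)C(F)(F)F)C[C@@H]2C(C)(C)O1 | intermediate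
12 | 2-butoxydiene: 1-butoxyethenyl group on C5 of the C5=C1 cycloheptene, 8,11-acetonide | CC1(C)O[C@@H]2C[C@H](C)C=C(C(=C)OCCCC)C[C@@H]2C(C)(C)O1 | intermediate (not isolated)
13 | methyl ketone: acetyl group on C5 of the C1=C5 cycloheptene, 8,11-acetonide (7S,8R,10S) | CC1(C)O[C@@H]2C[C@H](C)C=C(C(C)=O)C[C@@H]2C(C)(C)O1 | intermediate
14 | trimethylsilyl enol ether of 15 (C4=C5 enol ether, allyl on C1) | CC1(C)O[C@@H]2C[C@H](C)[C@@H](CC=C)C(=C(C)O[Si](C)(C)C)C[C@@H]2C(C)(C)O1 | intermediate (not isolated)
15 | keto alkene (1R,5R,7S,8R,10S): allyl on C1 trans to C14, acetyl on C5, 8,11-acetonide | CC1(C)O[C@@H]2C[C@H](C)[C@@H](CC=C)[C@H](C(C)=O)C[C@@H]2C(C)(C)O1 | intermediate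
16 | ozonide (1,2,4-trioxolane) of 15 | CC1(C)O[C@@H]2C[C@H](C)[C@@H](CC3OCOO3)[C@H](C(C)=O)C[C@@H]2C(C)(C)O1 | intermediate (not isolated)
17 | (1R,5R,7S,8R,10S)-8,11-(isopropylidenedioxy)-4-oxo-3,4-secoguaian-3-al | CC1(C)O[C@@H]2C[C@H](C)[C@@H](CC=O)[C@H](C(C)=O)C[C@@H]2C(C)(C)O1 | intermediate
18 | 4-hydroxy-8,11-(isopropylidenedioxy)guaian-3-one (1R,7S,8R,10S; mixture at C4 and C5) | CC1(C)O[C@@H]2C[C@H](C)[C@H]3CC(=O)C(C)(O)C3C[C@@H]2C(C)(C)O1 | intermediate
19 | C4 chlorosulfite of 18 | CC1(C)O[C@@H]2C[C@H](C)[C@H]3CC(=O)C(C)(OS(Cl)=O)C3C[C@@H]2C(C)(C)O1 | intermediate (not isolated)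
20 | 8,11-(isopropylidenedioxy)guai-4(15)-en-3-one | CC1(C)O[C@@H]2C[C@H](C)[C@H]3CC(=O)C(=C)C3C[C@@H]2C(C)(C)O1 | intermediate (not isolated)
21 | (1R,7S,8R,10S)-8,11-(isopropylidenedioxy)guai-4-en-3-one | CC1(C)O[C@@H]2C[C@H](C)[C@H]3CC(=O)C(C)=C3C[C@@H]2C(C)(C)O1 | intermediate
22 | (1R,7S,8R,10S)-8,11-dihydroxyguai-4-en-3-one | O[C@@H]1C[C@H](C)[C@H]2CC(=O)C(C)=C2C[C@@H]1C(C)(C)O | intermediate
23 | angelic acid, (Z)-2-methylbut-2-enoic acid | C/C=C(/C)C(O)=O | starting material
24 | angelic 2,4,6-trichlorobenzoic anhydride | C/C=C(/C)C(=O)OC(=O)c1c(Cl)cc(Cl)cc1Cl | intermediate (not isolated)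
25 | (1R,7S,8R,10S)-8-angeloyloxy-11-hydroxyguai-4-en-3-one | C/C=C(/C)C(=O)O[C@@H]1C[C@H](C)[C@H]2CC(=O)C(C)=C2C[C@@H]1C(C)(C)O | intermediate
26 | torilin, (1R,7S,8R,10S)-11-acetoxy-8-angeloyloxyguai-4-en-3-one | C/C=C(/C)C(=O)O[C@@H]1C[C@H](C)[C@H]2CC(=O)C(C)=C2C[C@@H]1C(C)(C)OC(C)=O | target

**Step count.** Total: 15 steps. Longest linear sequence: 14 steps (steps 1 and 3–15, from 1).

**Steps most likely to fail**

Step 3. The cyclopropanation of the 1,1-disubstituted enol ether may proceed with incomplete enantiofacial control, or a trans-divinylcyclopropane may form that reaches the Cope manifold only through ring opening, which erodes enantiomeric purity. The fallback adds a resolution to catalyst control. It sets out from 8 of insufficient enantiomeric purity. Lipase-mediated transesterification (Candida antarctica lipase B, vinyl acetate, MTBE, 30 °C) is expected to acylate the major (8R) enantiomer preferentially (large substituent C7, medium substituent C9), giving the acetate of 8 F1. This is separated from the unreacted minor enantiomer and treated with MeMgBr as in step 5 (one more equivalent cleaves the acetate), which comes back to the route at 9.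

Step 4. Hydride delivery may show poor facial selectivity with respect to the remote C10 methyl group, or poor cis selectivity with respect to the ester. The fallback replaces substrate control by catalyst control followed by inversion. It sets out from 7, isolated after the ethanolysis. Asymmetric hydrogenation with dynamic kinetic resolution ([RuCl(p-cymene)((S)-BINAP)]Cl or its enantiomer, whichever fixes C7 as in 8; H2 at 50 bar, EtOH–CH2Cl2) should give the trans-hydroxy ester F2, in which C8 is epimeric. Mitsunobu inversion at C8 (benzoic acid, PPh3, DIAD, THF) should give the cis-benzoate F3. MeMgBr as in step 5 (two further equivalents) then cleaves the benzoate and converts the ester, coming back to the route at 9.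

Step 11. Base-mediated aldol condensation of the methyl ketone enolate onto the aldehyde may compete, or the acyl-anion equivalent may add too slowly to the unactivated ketone. The fallback forms the same C3–C4 bond reductively. It sets out from 17. Intramolecular pinacol coupling (SmI2, THF, t-BuOH, −78 °C) should give the C3,C4-diol F4. Oxidation of its secondary hydroxyl only (2-iodoxybenzoic acid, DMSO, rt) comes back to the route at 18.

**Further compounds**
F1 | step 3 | ethyl (1S,2R,4S)-2-acetoxy-4-methyl-6-[(triisopropylsilyl)oxy]cyclohept-5-ene-1-carboxylate | CC(=O)O[C@@H]1C[C@H](C)C=C(O[Si](C(C)C)(C(C)C)C(C)C)C[C@@H]1C(=O)OCC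
F2 | step 4 | ethyl (1S,2S,4S)-2-hydroxy-4-methyl-6-[(triisopropylsilyl)oxy]cyclohept-5-ene-1-carboxylate | O[C@H]1C[C@H](C)C=C(O[Si](C(C)C)(C(C)C)C(C)C)C[C@@H]1C(=O)OCC
F3 | step 4 | ethyl (1S,2R,4S)-2-(benzoyloxy)-4-methyl-6-[(triisopropylsilyl)oxy]cyclohept-5-ene-1-carboxylate | O=C(O[C@@H]1C[C@H](C)C=C(O[Si](C(C)C)(C(C)C)C(C)C)C[C@@H]1C(=O)OCC)c1ccccc1
F4 | step 11 | 3,4-dihydroxy-8,11-(isopropylidenedioxy)guaiane (1R,7S,8R,10S; mixture at C3, C4 and C5) | CC1(C)O[C@@H]2C[C@H](C)[C@H]3CC(O)C(C)(O)C3C[C@@H]2C(C)(C)O1
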